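## The problem

Compound 23 is a daucane-type sesquiterpenoid ester in which a cyclopentane (C1–C5) is cis-fused along C1–C5 to a cycloheptene (C1, C5–C10). The numbering used throughout is: C1 the methyl-bearing quaternary fusion carbon, C2 and C3 the cyclopentane methylenes, C4 the isopropyl-bearing tertiary carbinol, C5 the fusion methine, C6 the carbon carrying the isovanillate, C7=C8 the alkene with a methyl group on C8, and C9 and C10 the remaining methylenes. Four contiguous stereocentres (1R,4R,5S,6R) must be set: the C1 methyl and the C5 hydrogen lie on one face, and the oxygens on C4 and C6 are cis to each other on the opposite face. C1 is quaternary and cannot be corrected later, so it has to come from an enantioselective reaction; once in place, a tether from C1 can dictate C5, and C5 together with the oxygen on C4 can dictate C6. The product is fragile: the allylic ester ionises easily to a methyl-stabilised allyl cation, the tertiary alcohol dehydrates under acid, and the free phenol does not tolerate organometallic reagents, so late steps must be few, cold and near neutral. The feature that invites a short solution is the sequence carbinol C4, C5, ester carbon C6 beside C7=C8(CH3). These are the three carbons of a Prins adduct between a ketone (C4) and the terminus (C5) of a 1,3-diene C5=C6–C7=C8, whose allyl cation C6–C7–C8 is stabilised by the C8 methyl and can be trapped at C6 by the carboxylate the target needs anyway.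

## Retrosynthesis

**23 to 22.** Only the O–Si bond of a protecting group separates target 23 from silyl ether 22. The phenol has to be masked for exactly as long as organoaluminium chemistry is in play, and buffered fluoride at 0 °C is the mildest possible last step for a molecule with an ionisable allylic ester and a tertiary alcohol. Nothing is simplified structurally; the forward reaction only has to spare the ester.

**22 to 17 and 20.** In 22 the bonds C4–C5 and C6–O are cut together. Cutting the acyl–oxygen bond alone would lead to a diol whose three contiguous stereocentres and two differentiated hydroxyls would still have to be made. Cutting C4–C5 alone, as an aldol, would leave C6 as a ketone to be reduced and acylated afterwards. The double cut removes one ring, two bonds and three of the four stereocentres at once, leaving the monocyclic dienyl ketone 17 with a single stereocentre, and acid 20. The forward reaction must add the diene through C5 and not C6, place the oxygen nucleophile on C6 and not C8, on the face of O4, and avoid proton loss. To bias the last two points the carboxylate is built into the Lewis acid as aluminium carboxylate 21, so that after C–C bond formation it sits on the aluminium held by O4, one six-membered array away from C6.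

**20 to 18.** The O–Si bond of 20 is cut to give isovanillic acid 18. The forward reaction silylates both acidic hydroxyls (19) and then frees the carboxyl group again, which is routine.

**17 to 13.** The ring C6–H bond of the diene is traced to a C6–O bond: 17 comes from ketal diene 16, this from dienyl triflate 15, and 15 from enone 13. The carbonyl group at C6 is kept in the retrosynthesis because it is what allows C1 to be made by conjugate addition; dehydration or hydrazone-based routes to the diene would be less regiodefined. The side-chain ketone is carried as a dioxolane in 13, 15 and 16 so that enolisation occurs only in the ring. The forward sequence needs kinetic enolisation at the single α' position and a mild ketal hydrolysis that the diene survives.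

**13 to 6 and 11.** The C1–C2 bond is cut. C1 is the only stereocentre of 17 and is quaternary, so forming it by face-selective conjugate addition of a three-carbon homoenolate equivalent (Grignard reagent 12 from iodide 11) to a β-methyl enone is the most direct answer. The acceptor is the C2-symmetric dienone 6, in which both enone units are equivalent, so there is no regiochemical question. The alternative cut C1–CH3 would need an unsymmetrical dienone with two competing β-carbons. The forward reaction is asked for enantiofacial control and for tolerance of the ketal.

**11 to 7 and 8.** Iodide 11 is traced through chloride 10 (halide exchange) and chloro ketone 9 (ketalisation) to isobutyryl chloride 7 and ethylene 8, with the C3–C4 bond cut. This acylation of an alkene delivers the isopropyl ketone and the two-carbon spacer with the halide already in place.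

**6 to 1 and 2.** Dienone 6 is traced through the saturated oxa-bridged ketone 5 and its unsaturated parent 4 to 2,5-dimethylfuran 2 and 1,3-dichloroacetone 1 (via chloro adduct 3). The (4+3) cycloaddition makes the seven-membered ring with both methyl groups and the carbonyl group in their final relationship; the ether bridge is then removed by double β-elimination. Ring-expansion or ring-closing routes to 6 would need more steps for the same symmetrical product.

## Roads not taken

**Alternative 1:** The cut is C5–C6 together with a temporary O–C4 bond. The precursor is (1E,2Z)-3-methyl-5-[(1R)-1-methyl-3-(propan-2-yl)cyclopent-2-en-1-yl]pent-2-enal oxime A1. Oxidation with hypochlorite unmasks its nitrile oxide function, which adds across the cyclopentene C4=C5 bond to give tricyclic isoxazoline A2, closing the seven-membered ring and the heterocycle in one step.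
- Merits: every step is of a known type, and the O–C4 and C5–C6 bonds form suprafacially, so the C4/C5 relationship is guaranteed by mechanism rather than by a transition-state preference. In this respect it is better than the chosen plan.
- Weak points: the dipolarophile is a hindered trisubstituted alkene and the ring being closed is seven-membered, so dimerisation of the dipole competes. A1 needs a geometrically pure Z-trisubstituted alkene. After A2 four more operations remain (N–O cleavage with imine hydrolysis, ketone reduction with control at C6, acylation, desilylation).
- Comparison: the chosen plan sets C6 and installs the ester in the ring-forming step itself, leaves one step after it, and uses a precursor (17) whose diene geometry is fixed by the ring. It pays for this with an unprecedented key step.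

**Alternative 2:** The cuts are C1–C5 and C9–C10. Base-induced loss of acetate from 2-[1-(tert-butyldimethylsilyloxy)-4-methylpent-4-enyl]-5-methyl-3-oxo-3,6-dihydro-2H-pyran-6-yl acetate A3 gives an oxidopyrylium dipole. This adds to the tethered 1,1-disubstituted alkene in a (5+2) cycloaddition to give the C5–O–C9-bridged tricyclic enone A4.
- Merits: both carbocycles and the quaternary C1 arise in one well-precedented step from a chain, which is more convergent in ring construction than the chosen plan.
- Weak points: the oxidation pattern of A4 does not match 23. C5 carries oxygen instead of hydrogen, C9 is oxygenated, C4 lacks the isopropyl group and C6 is a ketone. The bridge must be cleaved reductively with uncertain control of the C5 configuration, C9 deoxygenated, C4 oxidised and alkylated, and C6 reduced and acylated.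
- Comparison: for this target the long corrective sequence outweighs the elegant ring construction. The chosen plan forms only bonds that the target keeps.

**Alternative 3:** The cuts are C8–C9 and C6–C7, with C6–C9 formed in the backward sense. The cis-fused ketone A5 (3a-methyl-6-(propan-2-yl)-6-(triethylsilyloxy)hexahydropentalen-1(2H)-one, configured as in A7) is condensed with a secondary amine. The enamine function adds to methyl but-2-ynoate A6, and the fused aminocyclobutene opens on warming to give, after hydrolysis, the ring-enlarged keto ester A7 (methyl 6,8a-dimethyl-4-oxo-3-(propan-2-yl)-3-(triethylsilyloxy)-1,2,3,3a,4,7,8,8a-octahydroazulene-5-carboxylate).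
- Merits: the reaction type is known, and C1, C4 and C5 are set in a compact bicycle before the flexible seven-membered ring exists. On reliability of stereocontrol at C4 it is better than the chosen plan.
- Weak points: enamine formation next to the crowded ring fusion is slow. A7 carries an ester on C7 that must be removed from an sp2 carbon, followed by ketone reduction, acylation and two desilylations. A5 itself needs a multistep asymmetric synthesis at least as long as that of 17.
- Comparison: individually safer steps, but clearly more of them. The chosen plan sets against this a single ring-forming step that delivers the complete functional array.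

Key step: step 11

## Route

Step 1
Reactants: 1 1,3-dichloroacetone; 2 2,5-dimethylfuran
Product: 4 (1R,5S)-1,5-dimethyl-8-oxabicyclo[3.2.1]oct-6-en-3-one (meso), via chloro cycloadduct 3 (not isolated)
Conditions: Et3N, CF3CH2OH, 0 °C to rt; then Zn–Cu couple, NH4Cl, MeOH, rt
Reagents that add atoms: none
Why: Base-induced loss of HCl from 1 in the ionising fluoroalcohol gives a chloro-substituted oxyallyl cation that undergoes (4+3) cycloaddition with the electron-rich furan 2; zinc then removes the α-chlorine of crude 3 reductively. The product is meso, so no stereochemical question arises.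

Step 2
Reactants: 4 (1R,5S)-1,5-dimethyl-8-oxabicyclo[3.2.1]oct-6-en-3-one
Product: 5 (1R,5S)-1,5-dimethyl-8-oxabicyclo[3.2.1]octan-3-one (meso)
Conditions: H2 (1 atm), 10% Pd on carbon, EtOAc, rt
Reagents that add atoms: none
Why: Heterogeneous catalytic hydrogenation saturates the strained bicyclic alkene without touching the ketone; removing this unsaturation prevents formation of a tropone in the next step.

Step 3
Reactants: 5 (1R,5S)-1,5-dimethyl-8-oxabicyclo[3.2.1]octan-3-one
Product: 6 3,6-dimethylcyclohepta-2,6-dien-1-one
Conditions: p-TsOH·H2O (0.2 equiv), toluene, reflux, azeotropic removal of water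
Reagents that add atoms: none
Why: Acid-mediated double β-elimination, the established way of unravelling hydrogenated oxyallyl–furan adducts to cyclohepta-2,6-dienones: each tertiary C–O bond opens through the enol (retro-oxa-Michael, then dehydration of a tertiary β-hydroxy ketone). Removal of water drives the equilibria to the cross-conjugated dienone, in which both trisubstituted alkenes are conjugated with the carbonyl group.

Step 4
Reactants: 7 isobutyryl chloride; 8 ethylene
Product: 9 1-chloro-4-methylpentan-3-one
Conditions: AlCl3, CH2Cl2, 0 °C, ethylene bubbled through; ice-cold dilute HCl work-up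
Reagents that add atoms: none
Why: Friedel–Crafts-type acylation of an alkene: the acylium ion adds to ethylene and chloride from AlCl4− closes the sequence, giving the β-chloroethyl ketone.

Step 5
Reactants: 9 1-chloro-4-methylpentan-3-one
Product: 10 2-(2-chloroethyl)-2-(propan-2-yl)-1,3-dioxolane
Conditions: HOCH2CH2OH, HC(OEt)3, p-TsOH·H2O (cat.), CH2Cl2, rt
Reagents that add atoms: ethylene glycol, OCCO
Why: Acid-catalysed ketalisation with an orthoester as water scavenger runs at room temperature, which avoids loss of HCl from the β-chloro ketone. The dioxolane masks the carbonyl group for the organomagnesium and enolate chemistry that follows.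

Step 6
Reactants: 10 2-(2-chloroethyl)-2-(propan-2-yl)-1,3-dioxolane
Product: 11 2-(2-iodoethyl)-2-(propan-2-yl)-1,3-dioxolane
Conditions: NaI, acetone, reflux
Reagents that add atoms: sodium iodide, [Na+].[I-]
Why: Finkelstein exchange (SN2 at a primary carbon, driven by precipitation of NaCl) gives the iodide, which inserts magnesium in diethyl ether at room temperature, where the β-metallo ketal is stable.

Step 7
Reactants: 11 2-(2-iodoethyl)-2-(propan-2-yl)-1,3-dioxolane; 6 3,6-dimethylcyclohepta-2,6-dien-1-one
Product: 13 (6R)-3,6-dimethyl-6-{2-[2-(propan-2-yl)-1,3-dioxolan-2-yl]ethyl}cyclohept-2-en-1-one, via Grignard reagent 12 (not isolated)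
Conditions: Mg, Et2O, rt; then added to 6, Cu(OTf)2 (5 mol %), chiral C2-symmetric imidazolinium chloride (carbene precursor, 6 mol %), Et2O, −30 °C; aq. NH4Cl
Reagents that add atoms: none
Why: Copper–N-heterocyclic carbene-catalysed asymmetric conjugate addition of a primary alkyl Grignard reagent to a β-methyl cycloalkenone is a known way to all-carbon quaternary centres; the chiral carbene ligand selects the enone face and sets C1 as R, the ligand enantiomer being chosen accordingly. Both enone units of the C2-symmetric dienone 6 give the same product, and the magnesium dienolate formed protects the second enone from further addition.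

Step 8
Reactants: 13 (6R)-3,6-dimethyl-6-{2-[2-(propan-2-yl)-1,3-dioxolan-2-yl]ethyl}cyclohept-2-en-1-one
Product: 15 (3R)-3,6-dimethyl-3-{2-[2-(propan-2-yl)-1,3-dioxolan-2-yl]ethyl}cyclohepta-1,6-dien-1-yl trifluoromethanesulfonate, via lithium dienolate 14 (not isolated)
Conditions: LiN(i-Pr)2, THF, −78 °C; then PhNTf2, −78 to 0 °C
Reagents that add atoms: N-phenylbis(trifluoromethanesulfonimide), O=S(=O)(N(c1ccccc1)S(=O)(=O)C(F)(F)F)C(F)(F)F
Why: Kinetic deprotonation of the enone at its only α' position (the methylene between the carbonyl group and the quaternary carbon) gives the cross-conjugated lithium dienolate 14, which is O-sulfonylated by PhNTf2. The quaternary stereocentre is not touched.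

Step 9
Reactants: 15 (3R)-3,6-dimethyl-3-{2-[2-(propan-2-yl)-1,3-dioxolan-2-yl]ethyl}cyclohepta-1,6-dien-1-yl trifluoromethanesulfonate
Product: 17 1-[(1R)-1,5-dimethylcyclohepta-2,4-dien-1-yl]-4-methylpentan-3-one, via ketal diene 16 (not isolated)
Conditions: Pd(OAc)2 (5 mol %), PPh3 (10 mol %), HCO2H, n-Bu3N, DMF, 60 °C; then pyridinium p-toluenesulfonate, acetone/H2O, 40 °C
Reagents that add atoms: water, O
Why: Zerovalent palladium inserts into the C–OTf bond and formate delivers hydride with loss of CO2 (enol triflate reduction), giving the 1,3-diene with its double bonds fixed by the position of the former enolate. Mild aqueous acid then hydrolyses the hindered dialkyl ketal faster than it protonates the diene.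

Step 10
Reactants: 18 isovanillic acid
Product: 20 3-[(tert-butyldimethylsilyl)oxy]-4-methoxybenzoic acid, via bis-silylated ester 19 (not isolated)
Conditions: TBSCl (2.5 equiv), imidazole, DMF, rt; then AcOH/THF/H2O (3:1:1), rt
Reagents that add atoms: tert-butyldimethylsilyl chloride, CC(C)(C)[Si](C)(C)Cl
Why: Silylation of both acidic hydroxyls followed by selective hydrolysis of the labile silyl ester leaves the aryl silyl ether. The phenol must be masked so that only the carboxyl group reacts with aluminium in step 11.

Step 11
Reactants: 17 1-[(1R)-1,5-dimethylcyclohepta-2,4-dien-1-yl]-4-methylpentan-3-one; 20 3-[(tert-butyldimethylsilyl)oxy]-4-methoxybenzoic acid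
Product: 22 (3R,3aS,4R,8aR)-3-hydroxy-6,8a-dimethyl-3-(propan-2-yl)-1,2,3,3a,4,7,8,8a-octahydroazulen-4-yl 3-[(tert-butyldimethylsilyl)oxy]-4-methoxybenzoate, via aluminium carboxylate 21 (not isolated)
Conditions: Me2AlCl (1.5 equiv), 20 (1.5 equiv), CH2Cl2, −78 to 0 °C; then 17, −78 to −40 °C; aq. KNaC4H4O6 quench at −40 °C
Reagents that add atoms: none
Why: Proposed new method: Me2AlCl deprotonates acid 20 with loss of methane to give the Lewis-acidic aluminium carboxylate 21, whose aluminium binds the ketone oxygen of 17; the diene terminus C5 attacks the activated carbonyl carbon C4, and the aluminate-bound carboxylate then collapses onto C6 of the C8-methyl-stabilised allyl cation, so that C4–C5 and C6–O form without a free proton or an external nucleophile. The closest known reactions are alkylaluminium halide-promoted intramolecular ketone–alkene Prins and carbonyl–ene cyclisations and Prins reactions terminated by a carboxylate to give 1,3-diol monoesters; the combination on a ketone–1,3-diene pair with inner-sphere ester delivery has not been shown. The cyclopentane closes in a 5-exo-trig mode with respect to the C5=C6 π bond (the carbonyl π bond is also exocyclic); attack through C6 would give a non-allylic cation and a bridged ring and is disfavoured. C5 is set by the three-atom tether from the C1 stereocentre, which can reach C5 only on its own face and so enforces the cis ring fusion. C4 is set by the orientation of the carbonyl group in the closing transition state: the isopropyl group points away from the seven-membered ring and the aluminium-bound oxygen lies over C6, which is favoured sterically and by attraction to the developing cation. C6 is set by delivery of the carboxylate from the aluminium on O4 through the six-membered array O4–Al–O–C6–C5–C4 to the cation face syn to O4, giving the cis O4/O6 relation. The step needs capture at C6 rather than C8, ester formation rather than proton loss, chloride capture or closure by O4, and survival of the ionisable allylic ester; these rest on the proximity of the aluminium-bound carboxylate to C6 (C8 is beyond easy reach), on the absence of free acid or base, and on reaction and quench at low temperature.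

Step 12
Reactants: 22 (3R,3aS,4R,8aR)-3-hydroxy-6,8a-dimethyl-3-(propan-2-yl)-1,2,3,3a,4,7,8,8a-octahydroazulen-4-yl 3-[(tert-butyldimethylsilyl)oxy]-4-methoxybenzoate
Product: 23 (3R,3aS,4R,8aR)-3-hydroxy-6,8a-dimethyl-3-(propan-2-yl)-1,2,3,3a,4,7,8,8a-octahydroazulen-4-yl 3-hydroxy-4-methoxybenzoate
Conditions: Bu4NF, AcOH, THF, 0 °C
Reagents that add atoms: none
Why: Fluoride cleaves the aryl silyl ether through Si–F bond formation; buffering with acetic acid keeps the phenoxide from promoting acyl transfer or elimination, and the tertiary alcohol and the allylic ester are not affected.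

## Compound list

1 | 1,3-dichloroacetone | ClCC(=O)CCl | starting material
2 | 2,5-dimethylfuran | Cc1ccc(C)o1 | starting material
3 | 2-chloro-1,5-dimethyl-8-oxabicyclo[3.2.1]oct-6-en-3-one (racemic, both epimers at the chlorine-bearing carbon) | O=C1CC2(C)C=CC(C)(O2)C1Cl | intermediate (not isolated)
4 | (1R,5S)-1,5-dimethyl-8-oxabicyclo[3.2.1]oct-6-en-3-one (meso) | O=C1C[C@]2(C)C=C[C@](C)(C1)O2 | intermediate
5 | (1R,5S)-1,5-dimethyl-8-oxabicyclo[3.2.1]octan-3-one (meso) | O=C1C[C@]2(C)CC[C@](C)(C1)O2 | intermediate
6 | 3,6-dimethylcyclohepta-2,6-dien-1-one | O=C1C=C(C)CCC(C)=C1 | intermediate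
7 | isobutyryl chloride | CC(C)C(Cl)=O | starting material
8 | ethylene | C=C | starting material
9 | 1-chloro-4-methylpentan-3-one | CC(C)C(=O)CCCl | intermediate
10 | 2-(2-chloroethyl)-2-(propan-2-yl)-1,3-dioxolane | CC(C)C1(CCCl)OCCO1 | intermediate
11 | 2-(2-iodoethyl)-2-(propan-2-yl)-1,3-dioxolane | CC(C)C1(CCI)OCCO1 | intermediate
12 | {2-[2-(propan-2-yl)-1,3-dioxolan-2-yl]ethyl}magnesium iodide | CC(C)C1(CC[Mg]I)OCCO1 | intermediate (not isolated)
13 | (6R)-3,6-dimethyl-6-{2-[2-(propan-2-yl)-1,3-dioxolan-2-yl]ethyl}cyclohept-2-en-1-one | O=C1C=C(C)CC[C@](C)(CCC2(C(C)C)OCCO2)C1 | intermediate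
14 | lithium (3R)-3,6-dimethyl-3-{2-[2-(propan-2-yl)-1,3-dioxolan-2-yl]ethyl}cyclohepta-1,6-dien-1-olate | [Li]OC1=C[C@@](C)(CCC2(C(C)C)OCCO2)CCC(C)=C1 | intermediate (not isolated)
15 | (3R)-3,6-dimethyl-3-{2-[2-(propan-2-yl)-1,3-dioxolan-2-yl]ethyl}cyclohepta-1,6-dien-1-yl trifluoromethanesulfonate | O=S(=O)(OC1=C[C@@](C)(CCC2(C(C)C)OCCO2)CCC(C)=C1)C(F)(F)F | intermediate
16 | 2-{2-[(1R)-1,5-dimethylcyclohepta-2,4-dien-1-yl]ethyl}-2-(propan-2-yl)-1,3-dioxolane | CC(C)C1(CC[C@@]2(C)CCC(C)=CC=C2)OCCO1 | intermediate (not isolated)
17 | 1-[(1R)-1,5-dimethylcyclohepta-2,4-dien-1-yl]-4-methylpentan-3-one | CC(C)C(=O)CC[C@@]1(C)CCC(C)=CC=C1 | intermediate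
18 | isovanillic acid (3-hydroxy-4-methoxybenzoic acid) | COc1ccc(C(=O)O)cc1O | starting material
19 | tert-butyldimethylsilyl 3-[(tert-butyldimethylsilyl)oxy]-4-methoxybenzoate | COc1ccc(C(=O)O[Si](C)(C)C(C)(C)C)cc1O[Si](C)(C)C(C)(C)C | intermediate (not isolated)
20 | 3-[(tert-butyldimethylsilyl)oxy]-4-methoxybenzoic acid | COc1ccc(C(=O)O)cc1O[Si](C)(C)C(C)(C)C | intermediate
21 | chloro(methyl)aluminium 3-[(tert-butyldimethylsilyl)oxy]-4-methoxybenzoate | COc1ccc(C(=O)O[Al](C)Cl)cc1O[Si](C)(C)C(C)(C)C | intermediate (not isolated)
22 | (3R,3aS,4R,8aR)-3-hydroxy-6,8a-dimethyl-3-(propan-2-yl)-1,2,3,3a,4,7,8,8a-octahydroazulen-4-yl 3-[(tert-butyldimethylsilyl)oxy]-4-methoxybenzoate | COc1ccc(C(=O)O[C@@H]2C=C(C)CC[C@]3(C)CC[C@@](O)(C(C)C)[C@H]23)cc1O[Si](C)(C)C(C)(C)C | intermediate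
23 | (3R,3aS,4R,8aR)-3-hydroxy-6,8a-dimethyl-3-(propan-2-yl)-1,2,3,3a,4,7,8,8a-octahydroazulen-4-yl 3-hydroxy-4-methoxybenzoate | COc1ccc(C(=O)O[C@@H]2C=C(C)CC[C@]3(C)CC[C@@](O)(C(C)C)[C@H]23)cc1O | target

## Step count and risks

Total step count: 12. Longest linear sequence: 8 steps (steps 1, 2, 3, 7, 8, 9, 11, 12 from 1 and 2; the branch from 7 and 8 through steps 4, 5, 6, 7, 8, 9, 11, 12 is equally long).

**Step 11 (key step, proposed new method).**
- What may go wrong: the allyl cation may lose a proton from C9 or the C8 methyl, or be captured by chloride or by the O4 alkoxide at C8, faster than the carboxylate is transferred. The carboxylate-bearing aluminium may also be too weak a Lewis acid to activate a hindered dialkyl ketone below the temperature at which the product ester re-ionises. Carboxylate ligands lower Lewis acidity and bridge aluminium centres, and the stabilised cation lives long enough to find other exits.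
- Fallback (known chemistry), setting out from 13 and returning at 22: hydrolysis of the dioxolane (pyridinium p-toluenesulfonate, acetone/H2O) gives (6R)-3,6-dimethyl-6-(4-methyl-3-oxopentyl)cyclohept-2-en-1-one F1. A reversible intramolecular aldol addition under thermodynamic control (KOt-Bu, t-BuOH/THF, 0 °C) lets the α' carbon C5 of the enone add to the isopropyl ketone. The tether again forces the cis fusion and the metal bridging both oxygens places O4 on the C6 side, giving (3R,3aR,8aR)-3-hydroxy-6,8a-dimethyl-3-(propan-2-yl)-2,3,3a,7,8,8a-hexahydroazulen-4(1H)-one F2. Chelation-controlled 1,2-reduction (Narasaka–Prasad conditions: Et2BOMe, NaBH4, THF/MeOH, −78 °C) should give the cis-diol (3R,3aS,4R,8aR)-6,8a-dimethyl-3-(propan-2-yl)-1,2,3,3a,4,7,8,8a-octahydroazulene-3,4-diol F3. Steglich acylation of the secondary allylic hydroxyl with acid 20 (EDC·HCl, DMAP, CH2Cl2; the tertiary hydroxyl does not react) rejoins the route at 22.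

**Step 7 (asymmetric conjugate addition).**
- What may go wrong: erosion of enantioselectivity or low conversion, because the ketal oxygens of 12 can chelate magnesium and copper and because β-metallo ketals decompose by 1,3-elimination if the reagent warms.
- Fallback, setting out from 6 and returning at 13: the same copper–carbene catalysis is run with 4-methylpent-3-enylmagnesium bromide, an unfunctionalised primary alkyl Grignard reagent in Et2O and the best-precedented nucleophile class. This gives (6S)-3,6-dimethyl-6-(4-methylpent-3-en-1-yl)cyclohept-2-en-1-one F4, which has the same spatial arrangement as 13 (the descriptor changes with substituent priorities). mCPBA epoxidises the isolated trisubstituted alkene in preference to the enone to give (6R)-6-[2-(3,3-dimethyloxiran-2-yl)ethyl]-3,6-dimethylcyclohept-2-en-1-one F5 (both epoxide epimers). BF3·OEt2-mediated Meinwald rearrangement (opening at the tertiary carbon, hydride shift) gives the keto-enone F1 already described. Selective ketalisation of its saturated ketone (ethylene glycol, HC(OEt)3, p-TsOH) returns to 13.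

**Step 3 (bridge opening).**
- What may go wrong: incomplete second elimination, or migration of the double bonds out of cross-conjugation into linearly conjugated or exocyclic isomers, because every intermediate forms reversibly under acid.
- Fallback, setting out from 5 and returning at 6: soft enolisation with Me3SiOTf/Et3N in CH2Cl2 opens one C–O bond by β-elimination without carbocations and gives racemic 3,6-dimethyl-6-(trimethylsilyloxy)cyclohept-2-en-1-one F6. A separate base-mediated E1cB elimination of silanolate (DBU, toluene, heat) then gives 6.

**Step 1 ((4+3) cycloaddition).**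
- What may go wrong: slow generation of the monochloro oxyallyl species, so that the haloketone is consumed by substitution or Favorskii-type pathways; bond formation to the methyl-bearing furan carbons is also hindered.
- Fallback, setting out from 2 and returning at 4: the oxyallyl species is generated reductively from 1,1,3,3-tetrabromoacetone with Zn–Cu couple in the presence of 2, giving 2,4-dibromo-1,5-dimethyl-8-oxabicyclo[3.2.1]oct-6-en-3-one F7 (mixture of bromide epimers). Zn–Cu couple with NH4Cl in MeOH debrominates it to 4.

## Further compounds

F1 | step 11 | (6R)-3,6-dimethyl-6-(4-methyl-3-oxopentyl)cyclohept-2-en-1-one | O=C1C=C(C)CC[C@](C)(CCC(=O)C(C)C)C1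
F2 | step 11 | (3R,3aR,8aR)-3-hydroxy-6,8a-dimethyl-3-(propan-2-yl)-2,3,3a,7,8,8a-hexahydroazulen-4(1H)-one | O=C1C=C(C)CC[C@]2(C)CC[C@@](O)(C(C)C)[C@H]12
F3 | step 11 | (3R,3aS,4R,8aR)-6,8a-dimethyl-3-(propan-2-yl)-1,2,3,3a,4,7,8,8a-octahydroazulene-3,4-diol | O[C@@H]1C=C(C)CC[C@]2(C)CC[C@@](O)(C(C)C)[C@H]12
F4 | step 7 | (6S)-3,6-dimethyl-6-(4-methylpent-3-en-1-yl)cyclohept-2-en-1-one | O=C1C=C(C)CC[C@](C)(CCC=C(C)C)C1
F5 | step 7 | (6R)-6-[2-(3,3-dimethyloxiran-2-yl)ethyl]-3,6-dimethylcyclohept-2-en-1-one (both epoxide epimers) | O=C1C=C(C)CC[C@](C)(CCC2OC2(C)C)C1
F6 | step 3 | 3,6-dimethyl-6-(trimethylsilyloxy)cyclohept-2-en-1-one (racemic) | O=C1C=C(C)CCC(C)(O[Si](C)(C)C)C1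
F7 | step 1 | 2,4-dibromo-1,5-dimethyl-8-oxabicyclo[3.2.1]oct-6-en-3-one (mixture of bromide epimers) | O=C1C(Br)C2(C)C=CC(C)(O2)C1Br
A1 | alternative 1 | (1E,2Z)-3-methyl-5-[(1R)-1-methyl-3-(propan-2-yl)cyclopent-2-en-1-yl]pent-2-enal oxime | O/N=C/C=C(C)\CC[C@]1(C)CCC(C(C)C)=C1
A2 | alternative 1 | tricyclic isoxazoline (C6 as C=N, ring oxygen on C4) | N1=C2C=C(C)CC[C@]3(C)CC[C@@](O1)(C(C)C)[C@H]23
A3 | alternative 2 | 2-[1-(tert-butyldimethylsilyloxy)-4-methylpent-4-enyl]-5-methyl-3-oxo-3,6-dihydro-2H-pyran-6-yl acetate (silyloxy carbon as in A4, ring stereocentres as a mixture) | C=C(C)CC[C@H](O[Si](C)(C)C(C)(C)C)C1OC(OC(C)=O)C(C)=CC1=O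
A4 | alternative 2 | oxygen-bridged tricyclic enone (bridge between C5 and C9, silyloxy at C4) | O=C1C=C(C)[C@H]2C[C@]3(C)CC[C@H](O[Si](C)(C)C(C)(C)C)[C@@]13O2
A5 | alternative 3 | cis-fused 3a-methyl-6-(propan-2-yl)-6-(triethylsilyloxy)hexahydropentalen-1(2H)-one | O=C1CC[C@]2(C)CC[C@@](O[Si](CC)(CC)CC)(C(C)C)[C@H]12
A6 | alternative 3 | methyl but-2-ynoate | CC#CC(=O)OC
A7 | alternative 3 | methyl 6,8a-dimethyl-4-oxo-3-(propan-2-yl)-3-(triethylsilyloxy)-1,2,3,3a,4,7,8,8a-octahydroazulene-5-carboxylate | O=C1C(C(=O)OC)=C(C)CC[C@]2(C)CC[C@@](O[Si](CC)(CC)CC)(C(C)C)[C@H]12
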